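- A straight line through Z misleads: carried past the end of the run, it books more Z than the Q charged allows, so I needed two times.

| setting | west | north-west | flask |
|---|---|---|---|
| Q | 0.14 M | 0.22 M | 0.10 M |
| X | 4 mM (held) | 4 mM (held) | 4.0 mM (held) |
| remark | run made earlier | run made earlier |  |
| time |  |  | 12 min |

| run | time / min | Z / % | Q / % |
|---|---|---|---|
| west | 4.00 | 30.5 | 49.9 |
| west | 8.00 | 59.7 | 29.7 |
| west | 10.0 | 69.5 | 21.2 |
| west | 15.0 | 91.1 | 6.4 |
| north-west | 2.00 | 10.8 | 64.8 |
| north-west | 5.00 | 26.1 | 54.0 |
| north-west | 10.0 | 52.5 | 33.9 |
| north-west | 15.0 | 75.4 | 18.4 |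

(scatter of a reading: 0.5 percentage points)

- at the start none of D is dissolved
- the numbers in the tables scatter by 0.5 percentage points (one standard deviation)
- steps thought possible: X <-> D; Q + D -> Z; Q <-> L; D -> J

- the Z standing at 12 min, as a percentage of the Q charged
- the change that raises the amount of Z at 12 min, in percent of the Q charged most ("none" if none brings more than 2 percentage points) (Saturday's / Thursday's / none)
- amount of Z at 12 min, in percent of the Q charged, after Saturday's

- Saturday's: doubling the transfer coefficient of X, all else as stated
- Thursday's: doubling the saturation concentration of X, all else as stated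

- West gave 10.4 mM min⁻¹ of Z up to 8.00 min and north-west 11.6 mM min⁻¹ up to 10.0 min, a rise smaller than that in charge, so I took west's slope as the straight-line rate for this flask, with Q the limiting reagent.
- For this flask I got 9.57 min: the clearing time, the charge of Q divided by the straight-line rate.
- The remainder, the charge less Z, holds cQ and cL; in west it fell from 30.5% to 8.90% between 10.0 min and 15.0 min, a tail time of 4.06 min.
- I joined line and tail where their slopes meet; the remainder is then tail over clearing time, 0.424, times e to the power of minus one minus the overrun over the tail time. The overrun of 2.43 min left 8.58%, so Z stood at 91.4%.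
- Thursday's, the doubled saturation concentration of X, I took to divide both times by 2, giving 99.6%. Saturday's, the doubled transfer coefficient of X, I took to divide the clearing time by 2, and with the tail held that gives 94.7%, so I chose Thursday's, with Saturday's between those figures.
- The forecast said 89.5%, Thursday's and 97.5%, holding that “gas transfer limits the rate until Q runs low”.
- The flask gave 90.5%, with Thursday's best by 9.4 percentage points against 7.4 points, and 97.9% after Saturday's.

    X ⇌ D, rate k1*(csat - [D]) (kL = 3.50 min⁻¹)
    Q + D → Z (k = 170 M⁻¹ min⁻¹)
    Q ⇌ L (K = 0.380, k = 2.00 min⁻¹)
    D → J (k = 0.370 min⁻¹)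

- In this flask, 1.20 min over the clearing time of 9.57 min gives 12.5%, and Z stood at 11.9%.
- The neighbouring flask, with the same charge, stopped at 3.0 min, before the line meets the tail; the same division gave 31.3%, and its Z stood at 29.8%.

The data are calculated with constants of no real substance, and the scatter is random.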